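**Retrosynthetic overview**
1. The target, (1R,3S)-1,3-bis(2,4,5-trimethoxyphenyl)butan-1-ol, is cut back to the (3S)-ketone at the benzylic carbinol carbon; the last step is a reagent-controlled ketone reduction that sets the carbinol centre.
2. The ketone is cut between the carbonyl carbon and the chain CH2 into 2-(2,4,5-trimethoxyphenyl)propene and 2,4,5-trimethoxybenzoic anhydride. A CuH-catalysed enantioselective anti-Markovnikov hydroacylation makes this bond and sets the CH(CH3) centre in the same operation, from two achiral precursors.
3. Enabling feature: the chain CH2 lies between the benzylic carbinol carbon and the benzylic methyl-bearing carbon. CH2–C(CH3)–aryl is therefore the C=C of a 2-arylpropene in disguise (the terminal =CH2 becomes the chain CH2, the aryl-bearing carbon takes up hydride), and the carbinol carbon with its 2,4,5-trimethoxyphenyl ring is an aroyl carbon.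
4. The alkene comes from 2′,4′,5′-trimethoxyacetophenone (Wittig methylenation); the anhydride comes from 2,4,5-trimethoxybenzoic acid (carbodiimide dehydration).
5. No ring is formed: both benzene rings are bought with their three methoxy groups in place.

Key step: step 3

Assumption: (S)-DTBM-SEGPHOS·CuH is taken to deliver hydride to that face of the aryl-bearing alkene carbon of 2 on which aryl → CH2 → CH3 runs clockwise (Re face, giving the 3S centre); if the sense proves opposite, the equally available (R)-ligand is used and nothing else changes.

**Step 1**
Reactants: 1 1-(2,4,5-trimethoxyphenyl)ethan-1-one (2′,4′,5′-trimethoxyacetophenone)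
Product: 2 1,2,4-trimethoxy-5-(prop-1-en-2-yl)benzene
Conditions: Ph3PCH3Br (1.5 equiv), KOtBu (1.4 equiv), THF, 0 °C to rt; filtration through basic alumina
Reagents that add atoms: methyltriphenylphosphonium bromide, C[P+](c1ccccc1)(c1ccccc1)c1ccccc1.[Br-]
Why: Wittig methylenation of an aryl methyl ketone with the non-stabilised ylide should give the 1,1-disubstituted alkene; no stereocentre is formed, and base-only handling protects the acid-sensitive electron-rich styrene.

**Step 2**
Reactants: 3 2,4,5-trimethoxybenzoic acid (two molecules)
Product: 4 2,4,5-trimethoxybenzoic anhydride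
Conditions: DCC (0.5 equiv per acid), CH2Cl2, 0 °C to rt; filtration of the urea
Reagents that add atoms: none
Why: Carbodiimide dehydration (O-acylisourea acylated by a second carboxylate) is the standard route to symmetrical aryl carboxylic anhydrides.

**Step 3**
Reactants: 2 1,2,4-trimethoxy-5-(prop-1-en-2-yl)benzene; 4 2,4,5-trimethoxybenzoic anhydride (1.3 equiv)
Product: 6 (3S)-1,3-bis(2,4,5-trimethoxyphenyl)butan-1-one, via alkylcopper 5 (not isolated)
Conditions: Cu(OAc)2 (5 mol %), (S)-DTBM-SEGPHOS (5.5 mol %), (MeO)2MeSiH (1.5 equiv), THF, 40 °C; then sat. aq NaHCO3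
Reagents that add atoms: none
Why: Proposed new method: the ligated copper hydride formed from Cu(OAc)2, the bisphosphine and the silane should add syn across the 1,1-disubstituted alkene of 2 with copper on the terminal CH2 and hydride on the aryl-bearing carbon, and the primary alkylcopper 5 is then acylated at one aroyl carbon of 4 by addition–elimination, which forms the CH2–C(=O) bond and releases a copper carboxylate that the silane converts back into the hydride. The closest known reaction types are the CuH-catalysed enantioselective reductive coupling (hydroacylation) of vinylarenes with aryl carboxylic anhydrides and the CuH-catalysed anti-Markovnikov hydroamination of 1,1-disubstituted alkenes, which passes through the same kind of β-stereogenic primary alkylcopper; the union of the two on a 2-arylpropene is the untested part. No ring is closed. The only new stereocentre, the benzylic CH(CH3) carbon, is set in the hydrocupration by the C2-symmetric ligand, which has to tell aryl from methyl on the alkene carbon; it sits β to copper and then β to the carbonyl group and so cannot epimerise. Regioselectivity follows from the substitution pattern of 2, since a tertiary benzylic copper centre is sterically excluded. The step needs hydrocupration of 2 to outrun CuH reduction of 4 and of ketone 6, which the three methoxy donors and the ortho-methoxy group on each aroyl unit (poor hydride acceptors) and a near-stoichiometric amount of silane should secure.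

**Step 4**
Reactants: 6 (3S)-1,3-bis(2,4,5-trimethoxyphenyl)butan-1-one
Product: 7 (1R,3S)-1,3-bis(2,4,5-trimethoxyphenyl)butan-1-ol
Conditions: (S)-Me-CBS (20 mol %), BH3·SMe2 (1.0 equiv), THF, −20 °C; MeOH quench, pH 7 buffer; Et3N-deactivated silica
Reagents that add atoms: none
Why: Corey–Bakshi–Shibata reduction: the ketone should bind the ring boron of the (S)-oxazaborolidine anti to the aryl group (the large substituent) and receive hydride on its Si face, giving the R benzylic alcohol as with acetophenones; the 3S centre is remote and not epimerisable, so the new centre is reagent-controlled.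

**Compound list**
1 | 1-(2,4,5-trimethoxyphenyl)ethan-1-one | CC(=O)c1cc(OC)c(OC)cc1OC | starting material
2 | 1,2,4-trimethoxy-5-(prop-1-en-2-yl)benzene | C=C(C)c1cc(OC)c(OC)cc1OC | intermediate
3 | 2,4,5-trimethoxybenzoic acid | COc1cc(OC)c(C(=O)O)cc1OC | starting material
4 | 2,4,5-trimethoxybenzoic anhydride | COc1cc(OC)c(C(=O)OC(=O)c2cc(OC)c(OC)cc2OC)cc1OC | intermediate
5 | [(2R)-2-(2,4,5-trimethoxyphenyl)propyl]copper(I) bound to the bisphosphine (ligand not drawn; same spatial arrangement as 3S in 6, descriptor changes because CH2Cu outranks aryl) | [Cu]C[C@H](C)c1cc(OC)c(OC)cc1OC | intermediate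
6 | (3S)-1,3-bis(2,4,5-trimethoxyphenyl)butan-1-one | COc1cc(OC)c(C(=O)C[C@H](C)c2cc(OC)c(OC)cc2OC)cc1OC | intermediate
7 | (1R,3S)-1,3-bis(2,4,5-trimethoxyphenyl)butan-1-ol | COc1cc(OC)c([C@H](O)C[C@H](C)c2cc(OC)c(OC)cc2OC)cc1OC | target

**Step count**
Total steps: 4. Longest linear sequence: 3 (steps 1, 3, 4).

**Steps most likely to fail**

Step 3 (key step). Hydrocupration of the electron-rich, ortho-substituted alkene may be slow, so that direct hydride transfer from copper to the anhydride takes over. Over-reduction of the ketone in the flask would give the alcohol with uncontrolled carbinol configuration. Facial discrimination between aryl and methyl may also be insufficient. Fallback by known reactions that form the same CH2–C(=O) bond, setting out from 2 and returning at 6: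
- Copper-catalysed enantioselective hydroboration of 2 with pinacolborane (CuCl, NaOtBu, DTBM-SEGPHOS antipode chosen for the S product, or a chiral NHC–copper catalyst; known for 2-arylpropenes) should give (S)-4,4,5,5-tetramethyl-2-[2-(2,4,5-trimethoxyphenyl)propyl]-1,3,2-dioxaborolane F1.
- Oxidation (NaBO3·4H2O, THF/H2O) should give (R)-2-(2,4,5-trimethoxyphenyl)propan-1-ol F2 (descriptor changes, configuration does not).
- I2, PPh3, imidazole should give 1-[(2R)-1-iodopropan-2-yl]-2,4,5-trimethoxybenzene F3.
- Iodine–lithium exchange (t-BuLi, 2 equiv, Et2O, −78 °C) should give [(2S)-2-(2,4,5-trimethoxyphenyl)propyl]lithium F4.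
- F4 is added to the Weinreb amide N,2,4,5-tetramethoxy-N-methylbenzamide F5 (from anhydride 4 with MeNHOMe·HCl, Et3N, CH2Cl2) to give ketone 6.

Step 4. Facial selectivity may erode, because the ortho-methoxy group and the β-branched chain narrow the size difference seen by the oxazaborolidine and uncatalysed borane reduction can compete on a slow, electron-rich ketone. The very electron-rich benzylic alcohol may also ionise on acidic work-up. Fallback setting out from 6 and returning at 7: NaBH4, MeOH, 0 °C should give 7 together with its carbinol epimer (1S,3S)-1,3-bis(2,4,5-trimethoxyphenyl)butan-1-ol F6. The two are diastereomers and should be separable on deactivated silica or by crystallisation. F6 is oxidised back to 6 (MnO2, CH2Cl2) and recycled, so the material converges on 7 without a chiral reagent.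

Step 1. The basic ylide may enolise the ketone (incomplete conversion), and the electron-rich styrene may dimerise under traces of acid during isolation. Fallback (Peterson olefination) setting out from 1 and returning at 2: Me3SiCH2MgCl, CeCl3, THF, 0 °C should add to the carbonyl to give 2-(2,4,5-trimethoxyphenyl)-1-(trimethylsilyl)propan-2-ol F7. KH, THF, rt then eliminates silanolate to give 2 under basic conditions throughout.

**Further compounds**
F1 | step 3 | (S)-4,4,5,5-tetramethyl-2-[2-(2,4,5-trimethoxyphenyl)propyl]-1,3,2-dioxaborolane | CC1(C)OB(C[C@H](C)c2cc(OC)c(OC)cc2OC)OC1(C)C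
F2 | step 3 | (R)-2-(2,4,5-trimethoxyphenyl)propan-1-ol | OC[C@H](C)c1cc(OC)c(OC)cc1OC
F3 | step 3 | 1-[(2R)-1-iodopropan-2-yl]-2,4,5-trimethoxybenzene | IC[C@H](C)c1cc(OC)c(OC)cc1OC
F4 | step 3 | [(2S)-2-(2,4,5-trimethoxyphenyl)propyl]lithium | [Li]C[C@H](C)c1cc(OC)c(OC)cc1OC
F5 | step 3 | N,2,4,5-tetramethoxy-N-methylbenzamide | CON(C)C(=O)c1cc(OC)c(OC)cc1OC
F6 | step 4 | (1S,3S)-1,3-bis(2,4,5-trimethoxyphenyl)butan-1-ol | COc1cc(OC)c([C@@H](O)C[C@H](C)c2cc(OC)c(OC)cc2OC)cc1OC
F7 | step 1 | 2-(2,4,5-trimethoxyphenyl)-1-(trimethylsilyl)propan-2-ol | COc1cc(OC)c(C(C)(O)C[Si](C)(C)C)cc1OC
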